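The target is cut back to a trans-fused decalin aldehyde by removing C12–C17 and the palmitate; its rings A and B are then opened together at C5–C10 and C8–C9. The feature used is that the trans C5/C10 fusion, the C10 methyl, the C9 branch cis to it and an oxygen at C8 are the exact imprint of an intramolecular Diels–Alder reaction. One heating step joins an (E)-enal (C9=C10–C11) to an (E,E)-1-silyloxydiene (C5–C8) across the C1–C4 tether, closing both rings and setting C5, C8, C9 and C10 under control of the quaternary C4. The precursor is an acyclic all-E triene ester with C4 preset by enzymatic desymmetrisation.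

Key step: step 15

Assumption: the esterase is taken to cleave diester 9 in the sense usual for long-chain dimethyl 2-alkyl-2-methylmalonates, giving the (R)-half-ester 10; if the other ester group were cleaved, reducing the acid arm instead of the ester arm would give the same hydroxy ester 13.

Design note: in triene 22 the (E) dienophile geometry comes from a stereospecific cross-coupling, C11 stays at the alcohol level until the last step before cyclisation (no hydride reduction beside the C4 ester), and the silyl dienol ether is made only three steps before it is used.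

Step 1
Reactants: 1 but-2-yn-1-ol
Product: 2 tert-butyl(but-2-yn-1-yloxy)dimethylsilane
Conditions: TBSCl, imidazole, CH2Cl2, 0 °C → rt
Reagents that add atoms: tert-butyldimethylsilyl chloride, CC(C)(C)[Si](C)(C)Cl
Why: Silyl ether formation on a primary alcohol gives a group that is inert to the hydrozirconation, cross-coupling, esterase and hydride steps that follow.

Step 2
Reactants: 2 tert-butyl(but-2-yn-1-yloxy)dimethylsilane
Product: 4 (E)-tert-butyl[(3-iodobut-2-en-1-yl)oxy]dimethylsilane, via alkenyl-Cp2ZrCl complex 3 (not isolated)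
Conditions: Cp2Zr(H)Cl (2 equiv), THF, 50 °C; then I2, THF, 0 °C
Reagents that add atoms: iodine, II
Why: Hydrozirconation–iodination, in which syn addition of Zr–H, equilibration by excess hydride to the less hindered regioisomer (Zr on the methyl-bearing carbon) and iododezirconation with retention place iodine trans to CH2O, the (E) geometry that both later couplings pass on.

Step 3
Reactants: 5 dimethyl methylmalonate; 6 allyl bromide
Product: 7 dimethyl 2-methyl-2-(prop-2-en-1-yl)propanedioate
Conditions: NaH, THF, 0 °C → rt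
Reagents that add atoms: none
Why: Malonate alkylation (SN2 of the malonate anion on an allylic bromide) attaches C3–C1 as an allyl group to the future C4.

Step 4
Reactants: 7 dimethyl 2-methyl-2-(prop-2-en-1-yl)propanedioate; 4 (E)-tert-butyl[(3-iodobut-2-en-1-yl)oxy]dimethylsilane
Product: 9 dimethyl 2-[(4E)-6-(tert-butyldimethylsilyloxy)-4-methylhex-4-en-1-yl]-2-methylpropanedioate, via B-alkyl-9-BBN adduct 8 (not isolated)
Conditions: 9-BBN, THF, 0 °C → rt; then 4, Pd(dppf)Cl2 (5 mol%), AsPh3, Cs2CO3, DMF/H2O, rt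
Reagents that add atoms: none
Why: B-alkyl Suzuki–Miyaura coupling, in which anti-Markovnikov hydroboration of the terminal alkene and Pd(dppf)Cl2-catalysed sp3–sp2 coupling with retention at the alkenyl iodide form C1–C10 and give the trisubstituted C9=C10 alkene as the pure (E) isomer.

Step 5
Reactants: 9 dimethyl 2-[(4E)-6-(tert-butyldimethylsilyloxy)-4-methylhex-4-en-1-yl]-2-methylpropanedioate
Product: 10 (2R,6E)-8-(tert-butyldimethylsilyloxy)-2-(methoxycarbonyl)-2,6-dimethyloct-6-enoic acid
Conditions: pig-liver esterase, phosphate buffer pH 7.5/DMSO (9:1), rt, pH-stat (1 M NaOH); then 1 M HCl to pH 3, 0 °C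
Reagents that add atoms: water, O
Why: Enzymatic desymmetrisation of a prochiral 2-alkyl-2-methylmalonate, in which hydrolysis of one enantiotopic ester group sets the quaternary C4 and the hindered second ester is left intact.

Step 6
Reactants: 10 (2R,6E)-8-(tert-butyldimethylsilyloxy)-2-(methoxycarbonyl)-2,6-dimethyloct-6-enoic acid
Product: 12 (2S,6E)-8-(tert-butyldimethylsilyloxy)-2-(hydroxymethyl)-2,6-dimethyloct-6-enoic acid, via lithium carboxylate 11 (not isolated)
Conditions: LiN(SiMe3)2 (1.0 equiv), THF, −78 °C; then LiBH4, THF, 0 → 40 °C; 1 M HCl to pH 3, 0 °C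
Reagents that add atoms: none
Why: Chemoselective borohydride reduction, in which the carboxylate is inert to LiBH4 so that only the methyl ester arm is reduced to the CH2OH that becomes C5, the stereocentre being untouched.

Step 7
Reactants: 12 (2S,6E)-8-(tert-butyldimethylsilyloxy)-2-(hydroxymethyl)-2,6-dimethyloct-6-enoic acid
Product: 13 methyl (2S,6E)-8-(tert-butyldimethylsilyloxy)-2-(hydroxymethyl)-2,6-dimethyloct-6-enoate
Conditions: MeI, KHCO3, DMF, rt
Reagents that add atoms: iodomethane, CI
Why: Carboxylate O-alkylation (SN2 on MeI) turns the acid arm into the C19 methyl ester, the weak base leaving the primary alcohol unalkylated.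

Step 8
Reactants: 13 methyl (2S,6E)-8-(tert-butyldimethylsilyloxy)-2-(hydroxymethyl)-2,6-dimethyloct-6-enoate
Product: 14 methyl (2S,6E)-8-(tert-butyldimethylsilyloxy)-2-formyl-2,6-dimethyloct-6-enoate
Conditions: Dess–Martin periodinane, pyridine, CH2Cl2, 0 °C → rt
Reagents that add atoms: none
Why: Dess–Martin oxidation of the neopentyl alcohol gives the C5 aldehyde, which has no α-hydrogen and therefore cannot epimerise at C4.

Step 9
Reactants: 14 methyl (2S,6E)-8-(tert-butyldimethylsilyloxy)-2-formyl-2,6-dimethyloct-6-enoate; 15 [2-(1,3-dioxolan-2-yl)ethyl]triphenylphosphonium bromide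
Product: 16 methyl (2S,6E)-8-(tert-butyldimethylsilyloxy)-2-[(1Z)-3-(1,3-dioxolan-2-yl)prop-1-en-1-yl]-2,6-dimethyloct-6-enoate
Conditions: 15, KN(SiMe3)2, THF, −78 → 0 °C; then 14, −78 °C → rt
Reagents that add atoms: none
Why: Wittig olefination with a non-stabilised ylide adds C6–C8 as a masked aldehyde, and the (Z) geometry formed at C5=C6 does not matter because step 10 erases it.

Step 10
Reactants: 16 methyl (2S,6E)-8-(tert-butyldimethylsilyloxy)-2-[(1Z)-3-(1,3-dioxolan-2-yl)prop-1-en-1-yl]-2,6-dimethyloct-6-enoate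
Product: 18 methyl (2S,6E)-8-hydroxy-2,6-dimethyl-2-[(2E)-4-oxobut-2-en-1-yl]oct-6-enoate, via β,γ-unsaturated aldehyde 17 (not isolated)
Conditions: 1 M HCl, THF, 0 °C → rt; then DBU (0.1 equiv), CH2Cl2, 0 °C → rt
Reagents that add atoms: water, O
Why: Acid hydrolysis removes the dioxolane and the primary silyl ether in one operation, and base-mediated conjugation through the dienolate moves the double bond into the more stable (E)-2-enal, so that C5 becomes the CH2 whose deprotonation later builds the diene.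

Step 11
Reactants: 18 methyl (2S,6E)-8-hydroxy-2,6-dimethyl-2-[(2E)-4-oxobut-2-en-1-yl]oct-6-enoate
Product: 19 methyl (2S,6E)-2,6-dimethyl-2-[(2E)-4-oxobut-2-en-1-yl]-8-{[(2,2,2-trichloroethoxy)carbonyl]oxy}oct-6-enoate
Conditions: TrocCl, pyridine, CH2Cl2, 0 °C
Reagents that add atoms: 2,2,2-trichloroethyl chloroformate, ClC(=O)OCC(Cl)(Cl)Cl
Why: Carbonate formation masks the C11 alcohol with a group that withstands silyl triflate and amine and is later removed by zinc, which attacks neither a silyl dienol ether nor the C4 ester.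

Step 12
Reactants: 19 methyl (2S,6E)-2,6-dimethyl-2-[(2E)-4-oxobut-2-en-1-yl]-8-{[(2,2,2-trichloroethoxy)carbonyl]oxy}oct-6-enoate
Product: 20 methyl (2S,6E)-2-[(1E,3E)-4-(tert-butyldimethylsilyloxy)buta-1,3-dien-1-yl]-2,6-dimethyl-8-{[(2,2,2-trichloroethoxy)carbonyl]oxy}oct-6-enoate
Conditions: TBSOTf, Et3N, CH2Cl2, −78 → 0 °C
Reagents that add atoms: tert-butyldimethylsilyl trifluoromethanesulfonate, CC(C)(C)[Si](C)(C)OS(=O)(=O)C(F)(F)F
Why: Silyl dienol ether formation, in which O-silylation of the s-trans enal and γ-deprotonation at C5 by the amine give the (1E,3E)-1-silyloxydiene, the bulky quaternary C4 turning away from C7 in the new C5=C6 bond.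

Step 13
Reactants: 20 methyl (2S,6E)-2-[(1E,3E)-4-(tert-butyldimethylsilyloxy)buta-1,3-dien-1-yl]-2,6-dimethyl-8-{[(2,2,2-trichloroethoxy)carbonyl]oxy}oct-6-enoate
Product: 21 methyl (2S,6E)-2-[(1E,3E)-4-(tert-butyldimethylsilyloxy)buta-1,3-dien-1-yl]-8-hydroxy-2,6-dimethyloct-6-enoate
Conditions: Zn dust, THF/1 M aq NH4OAc, rt
Reagents that add atoms: none
Why: Reductive fragmentation of the trichloroethyl carbonate (two-electron reduction, β-elimination of chloride, loss of CO2) frees the allylic alcohol at near-neutral pH, which should spare the silyl dienol ether and the hindered methyl ester.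

Step 14
Reactants: 21 methyl (2S,6E)-2-[(1E,3E)-4-(tert-butyldimethylsilyloxy)buta-1,3-dien-1-yl]-8-hydroxy-2,6-dimethyloct-6-enoate
Product: 22 methyl (2S,6E)-2-[(1E,3E)-4-(tert-butyldimethylsilyloxy)buta-1,3-dien-1-yl]-2,6-dimethyl-8-oxooct-6-enoate
Conditions: MnO2, CH2Cl2, rt
Reagents that add atoms: none
Why: Allylic oxidation with MnO2 touches only the allylic alcohol, uses neither acid nor fluoride, and so completes the triene with the (E)-enal and the diene geometry intact.

Step 15
Reactants: 22 methyl (2S,6E)-2-[(1E,3E)-4-(tert-butyldimethylsilyloxy)buta-1,3-dien-1-yl]-2,6-dimethyl-8-oxooct-6-enoate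
Product: 23 methyl 8β-(tert-butyldimethylsilyloxy)-11-oxo-12,13,14,15,16,17-hexanorlabd-6-en-19-oate
Conditions: toluene (0.01 M), BHT (cat), 140 °C, sealed tube, base-washed glass
Reagents that add atoms: none
Why: A concerted, suprafacial [4+2] cycloaddition of normal electron demand joins the electron-poor enal C9=C10 to the electron-rich silyloxydiene C5=C6–C7=C8, the closest known reaction type being the thermal intramolecular Diels–Alder reaction of 1,7,9-decatrienes whose (E)-dienophile carries a terminal acceptor and an internal methyl group. Ring B closes as the new cyclohexene through the bonds C5–C10 and C8–C9, and ring A closes in the same event as the fused ring of the four-carbon tether C1–C4, which links diene terminus C5 to dienophile carbon C10. C9 and C10 are set by the (E) geometry of the dienophile (C11 cis to the C10 methyl), C5 and C8 by the (E,E) geometry of the diene (C4 and the silyloxy group on the same face), and their mutual relation by the endo approach of the formyl group, which places H-5 trans to the C10 methyl and the silyloxy group cis to C11 (8β). The absolute sense of all four centres follows from C4, because in the chair-like tether the flatter methoxycarbonyl group takes the axial site facing the incoming C10 methyl while the C4 methyl stays equatorial. The step needs endo (trans-fusion) selectivity, which the terminal formyl group on an (E)-dienophile and the geminally substituted tether provide, and C4-facial selectivity, which rests only on the size difference between CO2Me and CH3 and is the weaker of the two, so a minor C4-facial isomer is expected and would be separated at this stage.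

Step 16
Reactants: 23 methyl 8β-(tert-butyldimethylsilyloxy)-11-oxo-12,13,14,15,16,17-hexanorlabd-6-en-19-oate
Product: 24 methyl 8β-(tert-butyldimethylsilyloxy)-11-oxo-12,13,14,15,16,17-hexanorlabdan-19-oate
Conditions: H2 (1 atm), Rh/Al2O3 (5%), EtOAc, rt
Reagents that add atoms: none
Why: Heterogeneous catalytic hydrogenation saturates the cis-disubstituted C6=C7 bond, Rh/Al2O3 being chosen to avoid hydrogenolysis of the allylic silyl ether and reduction of the aldehyde, and no stereocentre is created.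

Step 17
Reactants: 24 methyl 8β-(tert-butyldimethylsilyloxy)-11-oxo-12,13,14,15,16,17-hexanorlabdan-19-oate
Product: 25 methyl 8β-(tert-butyldimethylsilyloxy)-13,14,15,16,17-pentanorlabd-11-en-19-oate
Conditions: Ph3PCH3Br, KN(SiMe3)2, THF, −78 → 0 °C
Reagents that add atoms: methyltriphenylphosphonium bromide, C[P+](c1ccccc1)(c1ccccc1)c1ccccc1.[Br-]
Why: Wittig methylenation turns the C11 aldehyde into the C11=C12 vinyl group at low temperature, where addition to the carbonyl outruns enolisation, so the equatorial C9 centre and the β-silyloxy group are kept.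

Step 18
Reactants: 25 methyl 8β-(tert-butyldimethylsilyloxy)-13,14,15,16,17-pentanorlabd-11-en-19-oate; 4 (E)-tert-butyl[(3-iodobut-2-en-1-yl)oxy]dimethylsilane
Product: 27 methyl (13E)-8β,15-bis(tert-butyldimethylsilyloxy)-17-norlabd-13-en-19-oate, via B-alkyl-9-BBN adduct 26 (not isolated)
Conditions: 9-BBN, THF, rt → 40 °C; then 4, Pd(dppf)Cl2 (5 mol%), AsPh3, Cs2CO3, DMF/H2O, rt
Reagents that add atoms: none
Why: B-alkyl Suzuki–Miyaura coupling, in which hydroboration puts boron on the terminal C12 and coupling with the (E)-iodide forms C12–C13 with retention, giving the complete (13E) side chain.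

Step 19
Reactants: 27 methyl (13E)-8β,15-bis(tert-butyldimethylsilyloxy)-17-norlabd-13-en-19-oate
Product: 28 methyl (13E)-8β,15-dihydroxy-17-norlabd-13-en-19-oate
Conditions: HF·pyridine, THF, 0 °C → rt
Reagents that add atoms: none
Why: Fluoride-mediated desilylation removes both silyl ethers, the hindered axial one at C8 more slowly, while the methyl ester and the trisubstituted alkene are inert.

Step 20
Reactants: 28 methyl (13E)-8β,15-dihydroxy-17-norlabd-13-en-19-oate; 29 palmitoyl chloride
Product: 30 methyl (13E)-15-(hexadecanoyloxy)-8β-hydroxy-17-norlabd-13-en-19-oate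
Conditions: 29 (1.05 equiv), pyridine, CH2Cl2, −20 → 0 °C
Reagents that add atoms: none
Why: Acylation with an acid chloride should be selective for the primary allylic C15 alcohol, because the axial C8 alcohol is flanked by C9 and lies syn to the C10 methyl.

Step 21
Reactants: 30 methyl (13E)-15-(hexadecanoyloxy)-8β-hydroxy-17-norlabd-13-en-19-oate
Product: 31 methyl (13E)-15-(hexadecanoyloxy)-8-oxo-17-norlabd-13-en-19-oate
Conditions: Dess–Martin periodinane, pyridine, CH2Cl2, rt
Reagents that add atoms: none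
Why: Dess–Martin oxidation of the secondary alcohol gives the C8 ketone under neutral conditions, and C9 keeps its equatorial side chain, which is also the thermodynamic arrangement.

Step 22
Reactants: 31 methyl (13E)-15-(hexadecanoyloxy)-8-oxo-17-norlabd-13-en-19-oate
Product: 32 methyl (13E)-15-(hexadecanoyloxy)labda-8(17),13-dien-19-oate
Conditions: Zn, CH2Br2, TiCl4, THF, 0 °C → rt; then 31, CH2Cl2, rt
Reagents that add atoms: dibromomethane, BrCBr
Why: Takai–Lombardo methylenation, in which the non-basic Zn/CH2Br2/TiCl4 reagent converts the hindered, enolisable ketone into the C8=C17 exocyclic alkene without attacking either ester or epimerising C9.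

Compound list
1 | but-2-yn-1-ol | CC#CCO | starting material
2 | tert-butyl(but-2-yn-1-yloxy)dimethylsilane | CC#CCO[Si](C)(C)C(C)(C)C | intermediate
3 | Cp2Zr(Cl)[(E)-4-(tert-butyldimethylsilyloxy)but-2-en-2-yl], Zr on the methyl-bearing carbon and trans to CH2O | C/C(=C\CO[Si](C)(C)C(C)(C)C)[Zr](Cl)(C1C=CC=C1)C1C=CC=C1 | intermediate
4 | (E)-tert-butyl[(3-iodobut-2-en-1-yl)oxy]dimethylsilane | C/C(I)=C\CO[Si](C)(C)C(C)(C)C | intermediate
5 | dimethyl methylmalonate | COC(=O)C(C)C(=O)OC | starting material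
6 | allyl bromide (3-bromoprop-1-ene) | C=CCBr | starting material
7 | dimethyl 2-methyl-2-(prop-2-en-1-yl)propanedioate | C=CCC(C)(C(=O)OC)C(=O)OC | intermediate
8 | dimethyl 2-[3-(9-borabicyclo[3.3.1]nonan-9-yl)propyl]-2-methylpropanedioate | COC(=O)C(C)(CCCB1C2CCCC1CCC2)C(=O)OC | intermediate
9 | dimethyl 2-[(4E)-6-(tert-butyldimethylsilyloxy)-4-methylhex-4-en-1-yl]-2-methylpropanedioate | CC(C)(C)[Si](C)(C)OC/C=C(C)/CCCC(C)(C(=O)OC)C(=O)OC | intermediate
10 | (2R,6E)-8-(tert-butyldimethylsilyloxy)-2-(methoxycarbonyl)-2,6-dimethyloct-6-enoic acid | CC(C)(C)[Si](C)(C)OC/C=C(C)/CCC[C@@](C)(C(=O)OC)C(=O)O | intermediate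
11 | lithium (2R,6E)-8-(tert-butyldimethylsilyloxy)-2-(methoxycarbonyl)-2,6-dimethyloct-6-enoate | CC(C)(C)[Si](C)(C)OC/C=C(C)/CCC[C@@](C)(C(=O)OC)C(=O)[O-].[Li+] | intermediate
12 | (2S,6E)-8-(tert-butyldimethylsilyloxy)-2-(hydroxymethyl)-2,6-dimethyloct-6-enoic acid | CC(C)(C)[Si](C)(C)OC/C=C(C)/CCC[C@@](C)(CO)C(=O)O | intermediate
13 | methyl (2S,6E)-8-(tert-butyldimethylsilyloxy)-2-(hydroxymethyl)-2,6-dimethyloct-6-enoate | CC(C)(C)[Si](C)(C)OC/C=C(C)/CCC[C@](C)(C(=O)OC)CO | intermediate
14 | methyl (2S,6E)-8-(tert-butyldimethylsilyloxy)-2-formyl-2,6-dimethyloct-6-enoate | CC(C)(C)[Si](C)(C)OC/C=C(C)/CCC[C@](C)(C(=O)OC)C=O | intermediate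
15 | [2-(1,3-dioxolan-2-yl)ethyl]triphenylphosphonium bromide | [Br-].C1COC(CC[P+](c2ccccc2)(c2ccccc2)c2ccccc2)O1 | starting material
16 | methyl (2S,6E)-8-(tert-butyldimethylsilyloxy)-2-[(1Z)-3-(1,3-dioxolan-2-yl)prop-1-en-1-yl]-2,6-dimethyloct-6-enoate | CC(C)(C)[Si](C)(C)OC/C=C(C)/CCC[C@](C)(C(=O)OC)/C=C\CC1OCCO1 | intermediate
17 | methyl (2S,6E)-8-hydroxy-2,6-dimethyl-2-[(1Z)-4-oxobut-1-en-1-yl]oct-6-enoate | OC/C=C(C)/CCC[C@](C)(C(=O)OC)/C=C\CC=O | intermediate
18 | methyl (2S,6E)-8-hydroxy-2,6-dimethyl-2-[(2E)-4-oxobut-2-en-1-yl]oct-6-enoate | OC/C=C(C)/CCC[C@](C)(C(=O)OC)C/C=C/C=O | intermediate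
19 | methyl (2S,6E)-2,6-dimethyl-2-[(2E)-4-oxobut-2-en-1-yl]-8-{[(2,2,2-trichloroethoxy)carbonyl]oxy}oct-6-enoate | ClC(Cl)(Cl)COC(=O)OC/C=C(C)/CCC[C@](C)(C(=O)OC)C/C=C/C=O | intermediate
20 | methyl (2S,6E)-2-[(1E,3E)-4-(tert-butyldimethylsilyloxy)buta-1,3-dien-1-yl]-2,6-dimethyl-8-{[(2,2,2-trichloroethoxy)carbonyl]oxy}oct-6-enoate | ClC(Cl)(Cl)COC(=O)OC/C=C(C)/CCC[C@](C)(C(=O)OC)/C=C/C=C/O[Si](C)(C)C(C)(C)C | intermediate
21 | methyl (2S,6E)-2-[(1E,3E)-4-(tert-butyldimethylsilyloxy)buta-1,3-dien-1-yl]-8-hydroxy-2,6-dimethyloct-6-enoate | OC/C=C(C)/CCC[C@](C)(C(=O)OC)/C=C/C=C/O[Si](C)(C)C(C)(C)C | intermediate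
22 | methyl (2S,6E)-2-[(1E,3E)-4-(tert-butyldimethylsilyloxy)buta-1,3-dien-1-yl]-2,6-dimethyl-8-oxooct-6-enoate (all-E triene, key-step precursor) | O=C/C=C(\C)CCC[C@](C)(C(=O)OC)/C=C/C=C/O[Si](C)(C)C(C)(C)C | intermediate
23 | methyl 8β-(tert-butyldimethylsilyloxy)-11-oxo-12,13,14,15,16,17-hexanorlabd-6-en-19-oate (trans-octalin aldehyde, key-step product) | [C@H]1(O[Si](C)(C)C(C)(C)C)C=C[C@@H]2[C@](C)(CCC[C@]2(C)C(=O)OC)[C@H]1C=O | intermediate
24 | methyl 8β-(tert-butyldimethylsilyloxy)-11-oxo-12,13,14,15,16,17-hexanorlabdan-19-oate | [C@H]1(O[Si](C)(C)C(C)(C)C)CC[C@@H]2[C@](C)(CCC[C@]2(C)C(=O)OC)[C@H]1C=O | intermediate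
25 | methyl 8β-(tert-butyldimethylsilyloxy)-13,14,15,16,17-pentanorlabd-11-en-19-oate | [C@H]1(O[Si](C)(C)C(C)(C)C)CC[C@@H]2[C@](C)(CCC[C@]2(C)C(=O)OC)[C@H]1C=C | intermediate
26 | methyl 12-(9-borabicyclo[3.3.1]nonan-9-yl)-8β-(tert-butyldimethylsilyloxy)-13,14,15,16,17-pentanorlabdan-19-oate | [C@H]1(O[Si](C)(C)C(C)(C)C)CC[C@@H]2[C@](C)(CCC[C@]2(C)C(=O)OC)[C@H]1CCB3C4CCCC3CCC4 | intermediate
27 | methyl (13E)-8β,15-bis(tert-butyldimethylsilyloxy)-17-norlabd-13-en-19-oate | [C@H]1(O[Si](C)(C)C(C)(C)C)CC[C@@H]2[C@](C)(CCC[C@]2(C)C(=O)OC)[C@H]1CC/C(C)=C/CO[Si](C)(C)C(C)(C)C | intermediate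
28 | methyl (13E)-8β,15-dihydroxy-17-norlabd-13-en-19-oate | [C@H]1(O)CC[C@@H]2[C@](C)(CCC[C@]2(C)C(=O)OC)[C@H]1CC/C(C)=C/CO | intermediate
29 | palmitoyl chloride (hexadecanoyl chloride) | CCCCCCCCCCCCCCCC(=O)Cl | starting material
30 | methyl (13E)-15-(hexadecanoyloxy)-8β-hydroxy-17-norlabd-13-en-19-oate | [C@H]1(O)CC[C@@H]2[C@](C)(CCC[C@]2(C)C(=O)OC)[C@H]1CC/C(C)=C/COC(=O)CCCCCCCCCCCCCCC | intermediate
31 | methyl (13E)-15-(hexadecanoyloxy)-8-oxo-17-norlabd-13-en-19-oate | O=C1CC[C@@H]2[C@](C)(CCC[C@]2(C)C(=O)OC)[C@H]1CC/C(C)=C/COC(=O)CCCCCCCCCCCCCCC | intermediate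
32 | methyl (13E)-15-(hexadecanoyloxy)labda-8(17),13-dien-19-oate (CNP0157008.1) | C=C1CC[C@@H]2[C@](C)(CCC[C@]2(C)C(=O)OC)[C@H]1CC/C(C)=C/COC(=O)CCCCCCCCCCCCCCC | target

Total step count: 22. Longest linear sequence: 21 steps (steps 1, 2 and 4–22, from but-2-yn-1-ol); 20 steps from dimethyl methylmalonate.

Steps most likely to fail

1. Step 15. The endo and C4-facial preferences may erode at the temperature the cycloaddition needs, and the silyl dienol ether may be lost or isomerise from (1E) to (1Z) before it cyclises. The fallback replaces the thermal reaction of a silyl dienol ether by a Lewis-acid-promoted cycloaddition of a dienyl acetate at low temperature. It sets out from 18: silylation of the C11 alcohol (TBSCl, imidazole) would give the silyl ether enal F1, and Ac2O with Et3N and DMAP would convert its enal into the (1E,3E)-dienyl acetate F2. HF·pyridine would then free the allylic alcohol F3 and MnO2 would oxidise it to the enal F4. Me2AlCl in CH2Cl2 at −78 to −20 °C would close both rings to the 8β-acetoxy aldehyde F5. Hydrogenation over Rh/Al2O3 would give the saturated aldehyde F6, Takai–Lombardo methylenation the vinyl compound F7, and NaOMe in MeOH the 8β-alcohol F8. Silylation of F8 with TBSOTf and 2,6-lutidine comes back to the route at 25.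

2. Step 5. The esterase may discriminate the two enantiotopic ester groups incompletely, or turn over the lipophilic diester too slowly, so that C4 is not obtained enantiomerically pure. The fallback gives up the enzymatic desymmetrisation for a separation of covalent diastereomers. It sets out from 9: mono-reduction with LiAlH(OtBu)3 in THF would give the racemic hydroxy ester F9, and acylation with (1S)-camphanic chloride (pyridine, DMAP) would give two camphanates. These would be separated by chromatography or crystallisation into the (2S)-camphanate F10 and the (2R)-camphanate F11, which is set aside. K2CO3 in MeOH would release the alcohol from F10 and come back to the route at 13, bypassing 10–12.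

3. Step 13. The silyl dienol ether may hydrolyse in the aqueous buffer before the carbonate is fully cleaved, or the heterogeneous zinc reduction may stall. The fallback switches to an acyl group that is removed by hydride under anhydrous conditions. It sets out from 18: acetylation (Ac2O, pyridine, DMAP) would give the acetate enal F12 and TBSOTf/Et3N the acetate dienol ether F13. i-Bu2AlH in CH2Cl2 at −78 °C would then cleave the unhindered acetate faster than it reduces the neopentyl-type C4 ester, and comes back to the route at 21.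

Further compounds
F1 | step 15 | methyl (2S,6E)-8-(tert-butyldimethylsilyloxy)-2,6-dimethyl-2-[(2E)-4-oxobut-2-en-1-yl]oct-6-enoate | CC(C)(C)[Si](C)(C)OC/C=C(C)/CCC[C@](C)(C(=O)OC)C/C=C/C=O
F2 | step 15 | methyl (2S,6E)-2-[(1E,3E)-4-acetoxybuta-1,3-dien-1-yl]-8-(tert-butyldimethylsilyloxy)-2,6-dimethyloct-6-enoate | CC(C)(C)[Si](C)(C)OC/C=C(C)/CCC[C@](C)(C(=O)OC)/C=C/C=C/OC(C)=O
F3 | step 15 | methyl (2S,6E)-2-[(1E,3E)-4-acetoxybuta-1,3-dien-1-yl]-8-hydroxy-2,6-dimethyloct-6-enoate | OC/C=C(C)/CCC[C@](C)(C(=O)OC)/C=C/C=C/OC(C)=O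
F4 | step 15 | methyl (2S,6E)-2-[(1E,3E)-4-acetoxybuta-1,3-dien-1-yl]-2,6-dimethyl-8-oxooct-6-enoate | O=C/C=C(\C)CCC[C@](C)(C(=O)OC)/C=C/C=C/OC(C)=O
F5 | step 15 | methyl 8β-acetoxy-11-oxo-12,13,14,15,16,17-hexanorlabd-6-en-19-oate | [C@H]1(OC(C)=O)C=C[C@@H]2[C@](C)(CCC[C@]2(C)C(=O)OC)[C@H]1C=O
F6 | step 15 | methyl 8β-acetoxy-11-oxo-12,13,14,15,16,17-hexanorlabdan-19-oate | [C@H]1(OC(C)=O)CC[C@@H]2[C@](C)(CCC[C@]2(C)C(=O)OC)[C@H]1C=O
F7 | step 15 | methyl 8β-acetoxy-13,14,15,16,17-pentanorlabd-11-en-19-oate | [C@H]1(OC(C)=O)CC[C@@H]2[C@](C)(CCC[C@]2(C)C(=O)OC)[C@H]1C=C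
F8 | step 15 | methyl 8β-hydroxy-13,14,15,16,17-pentanorlabd-11-en-19-oate | [C@H]1(O)CC[C@@H]2[C@](C)(CCC[C@]2(C)C(=O)OC)[C@H]1C=C
F9 | step 5 | racemic methyl (6E)-8-(tert-butyldimethylsilyloxy)-2-(hydroxymethyl)-2,6-dimethyloct-6-enoate | CC(C)(C)[Si](C)(C)OC/C=C(C)/CCCC(C)(C(=O)OC)CO
F10 | step 5 | methyl (2S,6E)-8-(tert-butyldimethylsilyloxy)-2,6-dimethyl-2-({[(1S,4R)-4,7,7-trimethyl-3-oxo-2-oxabicyclo[2.2.1]heptane-1-carbonyl]oxy}methyl)oct-6-enoate | CC(C)(C)[Si](C)(C)OC/C=C(C)/CCC[C@](C)(C(=O)OC)COC(=O)[C@@]12CC[C@@](C)(C(=O)O1)C2(C)C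
F11 | step 5 | methyl (2R,6E)-8-(tert-butyldimethylsilyloxy)-2,6-dimethyl-2-({[(1S,4R)-4,7,7-trimethyl-3-oxo-2-oxabicyclo[2.2.1]heptane-1-carbonyl]oxy}methyl)oct-6-enoate | CC(C)(C)[Si](C)(C)OC/C=C(C)/CCC[C@@](C)(C(=O)OC)COC(=O)[C@@]12CC[C@@](C)(C(=O)O1)C2(C)C
F12 | step 13 | methyl (2S,6E)-8-acetoxy-2,6-dimethyl-2-[(2E)-4-oxobut-2-en-1-yl]oct-6-enoate | CC(=O)OC/C=C(C)/CCC[C@](C)(C(=O)OC)C/C=C/C=O
F13 | step 13 | methyl (2S,6E)-8-acetoxy-2-[(1E,3E)-4-(tert-butyldimethylsilyloxy)buta-1,3-dien-1-yl]-2,6-dimethyloct-6-enoate | CC(=O)OC/C=C(C)/CCC[C@](C)(C(=O)OC)/C=C/C=C/O[Si](C)(C)C(C)(C)C
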